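**Plan**
- Retrosynthetic cuts: the C3 dioxolane and the 6′-O-methyl group come off first; the pyranone is cut at C3′=C4′ and at the lactone C2′–O1′ (Wittig olefination/lactonization of a salicylaldehyde); the benzene ring is cut at C5′–C6′ (thermal rearrangement of a 4-alkenyl-4-hydroxycyclobutenone); then the carbinol–alkenyl bond (alkenyllithium plus squarate) and the C7′–O bond (alkoxide plus dimethyl squarate).
- Terpene cuts: C9–C11 ([2,3]-Wittig–Still shift), C3–C4 (radical alkene–nitrile closure), C10–C1 and C10–CH3 (two α′-functionalizations of (R)-carvone).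
- Enabling feature: C6′, C7′, C8′ and C8a′ of the coumarin benzene ring carry four adjacent oxygens, the pattern of the four oxygen-bearing carbons of squaric acid. C4a′ and C5′ come from a two-carbon alkenyl unit. The crowded C7′–O–C11 ether, flanked by two oxygenated ring carbons, is made by addition–elimination on the squarate, not by substitution at C11.
- Forward order of rings: ring B is the carvone ring; ring A is closed by radical cyclization; the benzene ring is grown on the finished ether by electrocyclization; the pyranone ring is closed last.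
- Stereochemistry: C5 comes from (R)-carvone; C10 is set by Michael addition anti to the isopropenyl group; the α-epoxide (anti to the C10 methyl) becomes the 7α-hydroxyl by Wharton transposition, and its suprafacial [2,3] shift sets C9.

Key step: step 11

Remark on the chemistry: terpene carbons carry drimane numbers and coumarin carbons primed numbers; α/β refer to the usual drawing with the C10 methyl β. The target SMILES places the C9–CH2O bond trans to the C10 methyl (9-epi-drimane arrangement, 5α-H, 9β-H), and this is what is made. "Drk" stands for 3,3-ethylenedioxy-9-epi-drim-7-en-11-yl. 2-Bromo-3,3-diethoxyprop-1-ene, Bu3SnCH2I, Ph3P=CHCO2Et and isofraxidin are taken as purchasable.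

Step 1
Reactants: 1 (R)-carvone
Product: 3 6-methylcarvone (both C6 epimers), via lithium dienolate of carvone 2 (not isolated)
Conditions: LiN(i-Pr)2, THF, −78 °C; MeI, −78 → 0 °C
Reagents that add atoms: iodomethane, CI
Why: Kinetic α′-deprotonation gives the cross-conjugated lithium dienolate, whose C-methylation (enolate alkylation) is routine for carvone; the new centre forms as a mixture that is erased in step 2.

Step 2
Reactants: 3 6-methylcarvone
Product: 4 6-(2-cyanoethyl)-6-methylcarvone (cyanoethyl trans to isopropenyl)
Conditions: acrylonitrile, t-BuOK (0.2 equiv), t-BuOH/THF, 0 °C → rt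
Reagents that add atoms: acrylonitrile, C=CC#N
Why: Base-catalysed Michael addition (cyanoethylation) in a protic medium should protonate the adduct carbanion at once, so no second ring-forming Michael step follows and the conjugated α′-adduct is retained; the tertiary enolate is attacked anti to the neighbouring isopropenyl group, which sets C10 with the methyl cis and the chain trans to it.

Step 3
Reactants: 4 cyano enone
Product: 6 11-nordrim-7-ene-3,9-dione (trans-fused), via ketimine 5 (not isolated)
Conditions: Fe(acac)3 (0.3 equiv), PhSiH3, EtOH, 60 °C; then 1 M HCl, THF, rt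
Reagents that add atoms: water, O
Why: Hydrogen-atom transfer from an iron hydride to the 1,1-disubstituted alkene gives the tertiary C4 radical, which should close 6-exo onto the nitrile carbon (HAT-initiated radical alkene–nitrile cyclization); the ketimine is hydrolysed to the C3 ketone, and the trans ring fusion follows from the trans arrangement of the two arms fixed in step 2.

Step 4
Reactants: 6 enedione
Product: 7 3,3-ethylenedioxy-11-nordrim-7-en-9-one
Conditions: ethylene glycol, p-TsOH·H2O (cat.), benzene, reflux, azeotropic removal of water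
Reagents that add atoms: ethane-1,2-diol, OCCO
Why: Acid-catalysed ketalization should select the saturated C3 ketone over the conjugated C9 carbonyl, which is flanked by the quaternary C10 and the methylated C8 and is far less prone to ketal formation.

Step 5
Reactants: 7 ketal enone
Product: 8 7α,8α-epoxy-3,3-ethylenedioxy-11-nordriman-9-one
Conditions: 30% aq. H2O2, NaOH (0.5 equiv), MeOH, 0 °C
Reagents that add atoms: hydrogen peroxide, OO
Why: Weitz–Scheffer nucleophilic epoxidation; hydroperoxide should add axially to C7 on the α face, anti to the axial C10 methyl and trans to the C5–C4 bond as in carvone, so both new centres (C7, C8) carry α oxygen.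

Step 6
Reactants: 8 epoxy ketone
Product: 10 3,3-ethylenedioxy-11-nordrim-8-en-7α-ol, via epoxy hydrazone 9 (not isolated)
Conditions: N2H4·H2O (3 equiv), AcOH (0.2 equiv), MeOH, 0 °C → rt
Reagents that add atoms: none
Why: Wharton transposition; the hydrazone opens the epoxide and loses N2 to give the C8=C9 alkene while the C7–O bond is untouched, so the axial 7α-hydroxyl is retained.

Step 7
Reactants: 10 allylic alcohol
Product: 12 7α-[(tributylstannyl)methoxy]-3,3-ethylenedioxy-11-nordrim-8-ene, via potassium alkoxide 11 (not isolated)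
Conditions: KH, THF, 0 °C; Bu3SnCH2I, 18-crown-6 (cat.), 0 °C → rt
Reagents that add atoms: tributyl(iodomethyl)stannane, CCCC[Sn](CCCC)(CCCC)CI
Why: Williamson etherification of the secondary allylic alkoxide with the unhindered iodomethylstannane is the standard entry to Wittig–Still substrates.

Step 8
Reactants: 12 stannylmethyl ether
Product: 14 3,3-ethylenedioxy-9-epi-drim-7-en-11-ol (Drk-OH), via alkoxymethyllithium 13 (not isolated)
Conditions: n-BuLi, THF, −78 °C; aq. NH4Cl
Reagents that add atoms: none
Why: Tin–lithium exchange triggers the Wittig–Still [2,3]-sigmatropic shift, which is suprafacial, so the CH2O carbon passes from the axial 7α oxygen to the α face of C9 (anti to the C10 methyl), setting 9β-H and moving the alkene to C7=C8.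

Step 9
Reactants: 14 Drk-OH; 15 dimethyl squarate
Product: 17 3-methoxy-4-(Drk-oxy)cyclobut-3-ene-1,2-dione, via lithium alkoxide 16 (not isolated)
Conditions: n-BuLi (1.0 equiv), THF, −78 °C; cannulated into 15 (3 equiv), THF, −78 → −20 °C; aq. NH4Cl
Reagents that add atoms: none
Why: Addition–elimination of the alkoxide at a vinylogous ester carbon (squarate transesterification) forms the C11–O–C(sp2) bond without any substitution at C11, and the excess of dimethyl squarate should limit double exchange.

Step 10
Reactants: 17 mixed squarate; 18 2-bromo-3,3-diethoxyprop-1-ene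
Product: 20 4-[1-(diethoxymethyl)ethenyl]-4-hydroxy-3-methoxy-2-(Drk-oxy)cyclobut-2-en-1-one (both carbinol epimers), via 2-lithio-3,3-diethoxypropene 19 (not isolated)
Conditions: 18 (1.3 equiv), t-BuLi (2.6 equiv), THF, −78 °C; then 17, THF, −78 °C; aq. NH4Cl at −78 °C
Reagents that add atoms: none
Why: 1,2-Addition of an alkenyllithium to a squarate carbonyl; the two carbonyls are electronically alike, and the branched nucleophile is expected to take the one beside the methoxy-bearing carbon because the other is shielded by the terpenyl ether branched at C9 and C10, while the carbinol centre forms without control and is lost in step 11.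

Step 11
Reactants: 20 squarate adduct
Product: 23 2,5-dihydroxy-3-methoxy-4-(Drk-oxy)benzaldehyde diethyl acetal, via dienylketene 21 (not isolated), via cyclohexadienone 22 (not isolated)
Conditions: toluene (degassed, 0.02 M), 110 °C, Ar
Reagents that add atoms: none
Why: Heating should open the cyclobutenone by a conrotatory four-electron electrocyclic reaction in which the donor hydroxyl turns outward, so the alkenyl arm lies cis to the ketene in 21; six-electron disrotatory electrocyclization then joins the ketene carbon (future C6′) to the terminal CH2 (future C5′), and enolization of 22 gives the hydroquinone. This is the Moore rearrangement of squarate-derived 4-alkenyl-4-hydroxycyclobutenones to hydroquinones. The benzene ring is closed by a thermal 6π electrocyclization in which all six ring atoms (C4a′, C5′, C6′, C7′, C8′, C8a′) come from the ketene–diene chain. No stereocentre is formed and the carbinol centre disappears, so both epimers of 20 converge. The step needs torquoselective ring opening, secured by the hydroxyl on the carbinol carbon, and an unsubstituted alkene terminus, provided by the =CH2 of the acrolein acetal unit; the order OH, O-Drk, OMe, OH around the ring follows from the constitution of 20, and the dioxolane, acetal and trisubstituted alkene should be inert to neutral thermolysis under argon.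

Step 12
Reactants: 23 hydroquinone acetal
Product: 24 2,5-dihydroxy-3-methoxy-4-(Drk-oxy)benzaldehyde
Conditions: PPTS (cat.), acetone/H2O 10:1, 0 °C → rt, Ar
Reagents that add atoms: water, O
Why: Acetal hydrolysis; the acyclic acetal of an electron-rich benzaldehyde should ionize far faster than the hindered dioxolane, and any C3 ketone released early converges on the target in step 15.

Step 13
Reactants: 24 salicylaldehyde
Product: 27 6-hydroxy-8-methoxy-7-(Drk-oxy)coumarin, via (E)-cinnamate 25 (not isolated), via (Z)-cinnamate 26 (not isolated)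
Conditions: Ph3P=CHCO2Et (2.5 equiv), PhNEt2, 210 °C, Ar
Reagents that add atoms: ethyl (triphenylphosphoranylidene)acetate, CCOC(=O)C=P(c1ccccc1)(c1ccccc1)c1ccccc1
Why: Wittig olefination of the aldehyde with a stabilized ylide, thermal E-to-Z isomerization and lactonization onto the ortho hydroxyl is the classical one-pot coumarin synthesis, and the C6′ hydroxyl, para to the reacting phenol, cannot lactonize.

Step 14
Reactants: 27 hydroxycoumarin
Product: 28 6,8-dimethoxy-7-(Drk-oxy)coumarin
Conditions: MeI, K2CO3, acetone, 50 °C
Reagents that add atoms: iodomethane, CI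
Why: Williamson O-methylation of the only free phenol (C6′–OH), so no site selectivity is required.

Step 15
Reactants: 28 coumarin ketal
Product: 29 6,8-dimethoxy-7-[(3-oxo-9-epi-drim-7-en-11-yl)oxy]coumarin (target)
Conditions: 2 M HCl, THF, rt
Reagents that add atoms: water, O
Why: Acid hydrolysis of the dioxolane releases the C3 ketone, and the coumarin, aryl ether and trisubstituted alkene should be stable to dilute acid at room temperature.

**Compound list**
1 | (R)-carvone | CC1=CC[C@H](CC1=O)C(C)=C | starting material
2 | lithium dienolate of (R)-carvone (cross-conjugated, O–Li on C1, C1=C6) | CC1=CC[C@H](C=C1O[Li])C(C)=C | intermediate (not isolated)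
3 | 6-methylcarvone, C5 as in (R)-carvone, both C6 epimers | CC1=CC[C@H](C(C)C1=O)C(C)=C | intermediate
4 | 6-(2-cyanoethyl)-6-methylcarvone, cyanoethyl trans and methyl cis to the C5 isopropenyl group | CC1=CC[C@H]([C@](C)(CCC#N)C1=O)C(C)=C | intermediate
5 | 3-imino-11-nordrim-7-en-9-one (N–H ketimine; 5α-H, 10β-CH3) | O=C1C(C)=CC[C@H]2C(C)(C)C(=N)CC[C@]12C | intermediate (not isolated)
6 | 11-nordrim-7-ene-3,9-dione (trans-decalin; 5α-H, 10β-CH3) | O=C1C(C)=CC[C@H]2C(C)(C)C(=O)CC[C@]12C | intermediate
7 | 3,3-ethylenedioxy-11-nordrim-7-en-9-one | O=C1C(C)=CC[C@H]2C(C)(C)C3(OCCO3)CC[C@]12C | intermediate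
8 | 7α,8α-epoxy-3,3-ethylenedioxy-11-nordriman-9-one (8β-CH3) | O=C1[C@]2(C)O[C@@H]2C[C@H]3C(C)(C)C4(OCCO4)CC[C@]13C | intermediate
9 | hydrazone of 8 at C9 | NN=C1[C@]2(C)O[C@@H]2C[C@H]3C(C)(C)C4(OCCO4)CC[C@]13C | intermediate (not isolated)
10 | 3,3-ethylenedioxy-11-nordrim-8-en-7α-ol (axial hydroxyl) | O[C@@H]1C[C@H]2C(C)(C)C3(OCCO3)CC[C@]2(C)C=C1C | intermediate
11 | potassium alkoxide of 10 | [K]O[C@@H]1C[C@H]2C(C)(C)C3(OCCO3)CC[C@]2(C)C=C1C | intermediate (not isolated)
12 | 7α-[(tributylstannyl)methoxy]-3,3-ethylenedioxy-11-nordrim-8-ene | CCCC[Sn](CCCC)(CCCC)CO[C@@H]1C[C@H]2C(C)(C)C3(OCCO3)CC[C@]2(C)C=C1C | intermediate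
13 | 7α-(lithiomethoxy)-3,3-ethylenedioxy-11-nordrim-8-ene | [Li]CO[C@@H]1C[C@H]2C(C)(C)C3(OCCO3)CC[C@]2(C)C=C1C | intermediate (not isolated)
14 | 3,3-ethylenedioxy-9-epi-drim-7-en-11-ol (Drk-OH; CH2OH α on C9, 9β-H, 5α-H, 10β-CH3) | OC[C@@H]1C(C)=CC[C@H]2C(C)(C)C3(OCCO3)CC[C@]12C | intermediate
15 | dimethyl squarate | COC1=C(OC)C(=O)C1=O | starting material
16 | lithium alkoxide of 14 | [Li]OC[C@@H]1C(C)=CC[C@H]2C(C)(C)C3(OCCO3)CC[C@]12C | intermediate (not isolated)
17 | 3-methoxy-4-(Drk-oxy)cyclobut-3-ene-1,2-dione | COC1=C(OC[C@@H]2C(C)=CC[C@H]3C(C)(C)C4(OCCO4)CC[C@]23C)C(=O)C1=O | intermediate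
18 | 2-bromo-3,3-diethoxyprop-1-ene | CCOC(OCC)C(Br)=C | starting material
19 | 2-lithio-3,3-diethoxypropene | CCOC(OCC)C([Li])=C | intermediate (not isolated)
20 | 4-[1-(diethoxymethyl)ethenyl]-4-hydroxy-3-methoxy-2-(Drk-oxy)cyclobut-2-en-1-one, both carbinol epimers | CCOC(OCC)C(=C)C1(O)C(OC)=C(OC[C@@H]2C(C)=CC[C@H]3C(C)(C)C4(OCCO4)CC[C@]23C)C1=O | intermediate (key-step precursor)
21 | dienylketene: 5-(diethoxymethyl)-4-hydroxy-3-methoxy-2-(Drk-oxy)hexa-1,3,5-trien-1-one, ketene carbon cis to the alkenyl arm | O=C=C(OC[C@@H]1C(C)=CC[C@H]2C(C)(C)C3(OCCO3)CC[C@]12C)/C(OC)=C(/O)C(=C)C(OCC)OCC | intermediate (not isolated)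
22 | 5-(diethoxymethyl)-4-hydroxy-3-methoxy-2-(Drk-oxy)cyclohexa-2,4-dien-1-one | O=C1CC(C(OCC)OCC)=C(O)C(OC)=C1OC[C@@H]2C(C)=CC[C@H]3C(C)(C)C4(OCCO4)CC[C@]23C | intermediate (not isolated)
23 | 2,5-dihydroxy-3-methoxy-4-(Drk-oxy)benzaldehyde diethyl acetal | CCOC(OCC)c1cc(O)c(OC[C@@H]2C(C)=CC[C@H]3C(C)(C)C4(OCCO4)CC[C@]23C)c(OC)c1O | intermediate (key-step product)
24 | 2,5-dihydroxy-3-methoxy-4-(Drk-oxy)benzaldehyde | O=Cc1cc(O)c(OC[C@@H]2C(C)=CC[C@H]3C(C)(C)C4(OCCO4)CC[C@]23C)c(OC)c1O | intermediate
25 | ethyl (E)-3-[2,5-dihydroxy-3-methoxy-4-(Drk-oxy)phenyl]prop-2-enoate | CCOC(=O)/C=C/c1cc(O)c(OC[C@@H]2C(C)=CC[C@H]3C(C)(C)C4(OCCO4)CC[C@]23C)c(OC)c1O | intermediate (not isolated)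
26 | ethyl (Z)-3-[2,5-dihydroxy-3-methoxy-4-(Drk-oxy)phenyl]prop-2-enoate | CCOC(=O)/C=C\c1cc(O)c(OC[C@@H]2C(C)=CC[C@H]3C(C)(C)C4(OCCO4)CC[C@]23C)c(OC)c1O | intermediate (not isolated)
27 | 6-hydroxy-8-methoxy-7-(Drk-oxy)coumarin | Oc1cc2ccc(=O)oc2c(OC)c1OC[C@@H]1C(C)=CC[C@H]2C(C)(C)C3(OCCO3)CC[C@]12C | intermediate
28 | 6,8-dimethoxy-7-(Drk-oxy)coumarin | COc1cc2ccc(=O)oc2c(OC)c1OC[C@@H]1C(C)=CC[C@H]2C(C)(C)C3(OCCO3)CC[C@]12C | intermediate
29 | 6,8-dimethoxy-7-[(3-oxo-9-epi-drim-7-en-11-yl)oxy]coumarin (CNP0127079.1) | COc1cc2ccc(=O)oc2c(OC)c1OC[C@@H]1C(C)=CC[C@H]2C(C)(C)C(=O)CC[C@]12C | target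

**Step count**
Total steps: 15. Longest linear sequence: 15 steps from (R)-carvone; dimethyl squarate and the bromo acetal enter as purchased materials.

**Steps most likely to fail**

1. Step 10. The alkenyllithium may fail to discriminate between the two squarate carbonyls, since steric bias is the only control. Addition beside the terpenyl-ether carbon would, after rearrangement, place the terpenyl ether on C8′. The fallback leaves the squarate sequence at alcohol 14, which is coupled with purchased isofraxidin (7-hydroxy-6,8-dimethoxycoumarin) by Mitsunobu etherification (PPh3, DIAD, toluene, 0 → 60 °C). The acidic phenol attacks C11 of the oxyphosphonium salt and gives 28 directly, so no new compound arises (F0), and the route is rejoined at 28 for step 15. Substitution at the β-branched C11 is expected to be slow, so this is kept as the reserve.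

2. Step 3. The tertiary radical may be reduced to the isopropyl group or add to a second molecule before it closes onto the weakly electrophilic nitrile. The fallback sets out from 4: HBr in AcOH at 0 °C adds to the isopropenyl group to give the tertiary bromide 8-bromo-6-(2-cyanoethyl)-6-methyl-8,9-dihydrocarvone F1. Slow addition of Bu3SnH with AIBN in benzene at 80 °C then generates the same C4 radical under chain conditions at low stannane concentration. The 6-exo closure onto the nitrile is followed by hydrolysis with 1 M HCl, and the route is rejoined at 6.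

3. Step 6. Hydrazone formation at the C9 ketone, which lies between two fully substituted carbons, may be too slow, so that epoxide opening by hydrazine or decomposition takes over. The fallback sets out from 8: NaBH4 in MeOH reduces the ketone to the epoxy alcohol 7α,8α-epoxy-3,3-ethylenedioxy-11-nordriman-9-ol F2 (either C9 epimer serves). 1,1′-Thiocarbonyldiimidazole with DMAP in toluene at 80 °C gives the thiocarbonylimidazolide of that alcohol F3. Bu3SnH with AIBN in benzene at 80 °C then generates the C9 radical in a Barton–McCombie-type fragmentation; it opens the epoxide to the C7 alkoxy radical, and hydrogen transfer gives 10, where the route is rejoined.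

Further compounds
F0 | step 10 | none | none
F1 | step 3 | 8-bromo-6-(2-cyanoethyl)-6-methyl-8,9-dihydrocarvone (tertiary bromide of 4) | CC1=CC[C@H]([C@](C)(CCC#N)C1=O)C(C)(C)Br
F2 | step 6 | 7α,8α-epoxy-3,3-ethylenedioxy-11-nordriman-9-ol (C9 epimers) | OC1[C@]2(C)O[C@@H]2C[C@H]3C(C)(C)C4(OCCO4)CC[C@]13C
F3 | step 6 | O-(7α,8α-epoxy-3,3-ethylenedioxy-11-nordriman-9-yl) imidazole-1-carbothioate | S=C(OC1[C@]2(C)O[C@@H]2C[C@H]3C(C)(C)C4(OCCO4)CC[C@]13C)n1ccnc1
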